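**Retrosynthetic overview**
1. Target 22 ⇐ diol 20 by two regioselective acylations (equatorial 8-OH acetate first, axial 9-OH tiglate last); the isopropenyl group ⇐ tertiary C11 alcohol; the cis ring fusion ⇐ hydroxyl-directed hydrogenation of a Δ1(10) alkene.
2. The 8α,9α-diol ⇐ OsO4 on the γ,δ-alkene of the linear dienone 13 (Δ1(10),8-dien-2-one).
3. Dienone 13 ⇐ tricyclic enone 10 by acid fragmentation of the pinane cyclobutane (C9–C11), which releases C11 as a masked isopropenyl and makes C9 available for unsaturation.
4. Ring A ⇐ key intermolecular Michael addition of the 3-methylnopinone enolate to (E)-pent-3-en-2-one (C5–C4 bond), then intramolecular aldol condensation (C1–C10 bond).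
5. Ring order: ring B is present from the start as the six-membered ring of (−)-β-pinene/nopinone and carries the C7 stereocentre; ring A is annulated onto it; the cyclobutane is opened afterwards.

**Convention and assumption (one line):** eremophilane numbering is used (C2 = ketone, C4/C5 carry CH3-15/CH3-14, C7 carries C11, C8/C9 carry the oxygens, C10 = ring-fusion CH; β = face of CH3-14); all bicyclic compounds 11–22 have 4β-CH3, 5β-CH3 and the C7 side chain β; the ester in the target SMILES is read as (E) = tiglate; the target is (4S,5R,7R,8R,9S,10S). Commercial (−)-β-pinene of high ee is assumed.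

**Route**

Step 1
Reactants: 1 (−)-β-pinene
Product: 3 (+)-nopinone, via β-pinene ozonide 2 (not isolated)
Conditions: O3, CH2Cl2, −78 °C; then Me2S, −78 °C → rt
Reagents that add atoms: ozone, [O-][O+]=O
Why: Ozonolysis (Criegee cleavage) of the exocyclic methylene with reductive work-up gives the ketone without touching either bridgehead, so the (1R,5S) configuration (future C9 and C7) is taken from the chiral pool.

Step 2
Reactants: 3 (+)-nopinone
Product: 5 3-methylnopinone, via nopinone lithium enolate 4 (not isolated)
Conditions: LDA (1.05 eq), THF, −78 °C; then MeI, −78 → 0 °C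
Reagents that add atoms: iodomethane, CI
Why: Kinetic enolate alkylation in which C3 is the only enolisable position (the bridgehead cannot enolise, Bredt) and MeI enters anti to the gem-dimethyl bridge; this centre is re-enolised in step 3, so its ratio does not matter.

Step 3 (key step)
Reactants: 5 3-methylnopinone; 6 (E)-pent-3-en-2-one
Product: 8 Michael adduct (1,5-diketone), via sodium enolate 7 (not isolated)
Conditions: NaH (1.1 eq), 1,4-dioxane, 50 °C; then 6, 20 °C; 1 M HCl work-up
Reagents that add atoms: none
Why: Intermolecular Michael addition (first half of a Robinson annulation) in which the enone adds to the enolate face opposite the gem-dimethyl bridge, so the ring methyl (future C14) ends syn to the bridge (future 5β-CH3 cis to the 7β side chain), and the compact chelated sodium-enolate transition state in dioxane gives the cis-vicinal dimethyl arrangement at the new side-chain centre (future C4).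

Step 4
Reactants: 8 Michael adduct
Product: 10 tricyclic enone (9,11-cycloeremophil-1(10)-en-2-one), via tricyclic ketol 9 (not isolated)
Conditions: KOH (0.3 eq), MeOH, 65 °C
Reagents that add atoms: none
Why: Intramolecular aldol addition of the methyl-ketone enolate to the ring carbonyl followed by E1cB dehydration closes ring A, the carbinol centre of 9 being lost on dehydration while C4 and C5 are not enolisable.

Step 5
Reactants: 10 tricyclic enone
Product: 11 eremophila-1,9-diene-2,11-diyl diacetate
Conditions: Ac2O (5 eq), BF3·OEt2 (0.3 eq), Zn(OAc)2 (0.2 eq), CH2Cl2, 0 °C → rt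
Reagents that add atoms: acetic anhydride, CC(=O)OC(C)=O
Why: Lewis-acid-promoted cationic fragmentation of the strained C9–C11 cyclobutane bond (vinylogous retro-aldol/Grob type, as in acid cleavage of nopinone-type ketones) gives the heteroannular dienol, trapped as its acetate, and the tertiary C11 cation, trapped as the acetate; C7 keeps its configuration because its bonds are untouched.

Step 6
Reactants: 11 dienyl diacetate
Product: 13 11-acetoxyeremophila-1(10),8-dien-2-one, via 9-bromo enone 12 (not isolated)
Conditions: NBS (1.05 eq), DMF–H2O (20:1), 0 °C; then Li2CO3, LiBr, 100 °C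
Reagents that add atoms: none
Why: γ-Bromination of the dienol acetate followed by dehydrobromination is the classical route from a dienol acetate to the linear 4,6-dienone type system and creates no new stereocentre.

Step 7
Reactants: 13 dienone
Product: 14 11-acetoxy-8α,9α-dihydroxyeremophil-1(10)-en-2-one
Conditions: OsO4 (2 mol %), NMO (1.5 eq), acetone–H2O (5:1), rt
Reagents that add atoms: osmium tetroxide (catalytic), O=[Os](=O)(=O)=O; N-methylmorpholine N-oxide, C[N+]1([O-])CCOCC1; water, O
Why: Upjohn syn-dihydroxylation occurs at the more electron-rich γ,δ-alkene and from the α-face, anti to both the angular CH3-14 and the adjacent bulky 7β side chain, which sets the cis 8α,9α-diol trans to C11.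

Step 8
Reactants: 14 diol
Product: 15 11-acetoxy-8α,9α-(isopropylidenedioxy)eremophil-1(10)-en-2-one
Conditions: 2,2-dimethoxypropane, PPTS (cat.), CH2Cl2, rt
Reagents that add atoms: 2,2-dimethoxypropane, COC(C)(C)OC
Why: Acid-catalysed transketalisation protects the cis-diol as the acetonide, which also shields the α-face and removes the 9-OH as a directing group for step 10.

Step 9
Reactants: 15 enone acetonide
Product: 16 8α,9α-(isopropylidenedioxy)eremophil-1(10)-ene-2β,11-diol
Conditions: LiAlH4 (2.5 eq), THF, −78 → 0 °C; Fieser work-up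
Reagents that add atoms: none
Why: Hydride 1,2-reduction of the enone by axial attack from the α-face gives the pseudo-equatorial 2β-allylic alcohol (as with Δ4-3-keto steroids), and the same reagent reductively cleaves the tertiary acetate to the free C11 alcohol.

Step 10
Reactants: 16 allylic alcohol
Product: 17 8α,9α-(isopropylidenedioxy)-10βH-eremophilane-2β,11-diol
Conditions: H2 (1 atm), [Ir(cod)(PCy3)(py)]PF6 (5 mol %), CH2Cl2, rt
Reagents that add atoms: none
Why: Hydroxyl-directed homogeneous hydrogenation (Crabtree catalyst) delivers H2 to the β-face of C1=C10 syn to the 2β-OH, which sets 10β-H and therefore the cis ring fusion.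

Step 11
Reactants: 17 saturated diol
Product: 18 11-hydroxy-8α,9α-(isopropylidenedioxy)-10βH-eremophilan-2-one
Conditions: Dess–Martin periodinane (1.2 eq), CH2Cl2, 0 °C → rt
Reagents that add atoms: none
Why: Dess–Martin oxidation converts only the secondary 2-OH into the ketone (the tertiary alcohol cannot be oxidised), and neither α-carbon of the new ketone is a stereocentre.

Step 12
Reactants: 18 hydroxy ketone
Product: 19 8α,9α-(isopropylidenedioxy)-10βH-eremophil-11-en-2-one
Conditions: Burgess reagent (2 eq), toluene, 70 °C
Reagents that add atoms: none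
Why: Burgess dehydration (syn Ei elimination of the tertiary sulfamate) should favour the isopropenyl alkene because six methyl hydrogens compete with the single hindered H-7 next to the C8 oxygen; the minor Δ7(11) isomer is removed on AgNO3-impregnated silica.

Step 13
Reactants: 19 isopropenyl acetonide
Product: 20 8α,9α-dihydroxy-10βH-eremophil-11-en-2-one
Conditions: AcOH–H2O (4:1), 40 °C
Reagents that add atoms: none
Why: Mild acid-catalysed acetonide hydrolysis frees the cis-diol without hydrating or isomerising the 1,1-disubstituted alkene.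

Step 14
Reactants: 20 diol
Product: 21 8α-acetoxy-9α-hydroxy-10βH-eremophil-11-en-2-one
Conditions: Ac2O (1.1 eq), pyridine, CH2Cl2, −20 → 0 °C
Reagents that add atoms: acetic anhydride, CC(=O)OC(C)=O
Why: Regioselective acylation, because in the cis-decalin conformer with the 7β-isopropenyl group equatorial the 8α-OH is equatorial and accessible whereas the 9α-OH is axial, flanked by the ring fusion and 1,3-diaxial to C4.

Step 15
Reactants: 21 monoacetate
Product: 22 target, 8α-acetoxy-9α-tigloyloxy-10βH-eremophil-11-en-2-one
Conditions: tigloyl chloride (3 eq), DMAP (0.5 eq), pyridine, CH2Cl2, 40 °C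
Reagents that add atoms: tigloyl chloride, C/C=C(\C)C(Cl)=O
Why: DMAP-catalysed acylation (nucleophilic catalysis via the acylpyridinium) esterifies the remaining hindered axial 9α-OH, and the (E)-2-methylbut-2-enoate is configurationally stable under these amine-base conditions without trialkylamine.

**Compound list**
1 | (−)-β-pinene, (1S,5S)-6,6-dimethyl-2-methylidenebicyclo[3.1.1]heptane | CC1(C)[C@H]2CCC(=C)[C@@H]1C2 | starting material
2 | β-pinene ozonide (spiro-1,2,4-trioxolane at C2, mixture at the spiro carbon) | CC1(C)[C@H]2CCC3(OCOO3)[C@@H]1C2 | intermediate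
3 | (+)-nopinone, (1R,5S)-6,6-dimethylbicyclo[3.1.1]heptan-2-one | CC1(C)[C@H]2CCC(=O)[C@@H]1C2 | intermediate
4 | nopinone lithium enolate (C2–OLi, C2=C3) | CC1(C)[C@H]2CC=C(O[Li])[C@@H]1C2 | intermediate
5 | 3-methylnopinone (3-CH3 mainly trans to the gem-dimethyl bridge; epimer mixture usable) | CC1(C)[C@H]2C[C@H](C)C(=O)[C@@H]1C2 | intermediate
6 | (E)-pent-3-en-2-one | C/C=C/C(C)=O | starting material
7 | sodium enolate of 5 (C2–ONa, C2=C3(CH3)) | CC1(C)[C@H]2CC(C)=C(O[Na])[C@@H]1C2 | intermediate
8 | Michael adduct: 3-methyl-3-(4-oxopentan-2-yl)nopinone, 3-CH3 syn and side chain anti to the gem-dimethyl bridge, side-chain centre as in C4 of the target | CC1(C)[C@H]2C[C@@]([C@@H](C)CC(C)=O)(C)C(=O)[C@@H]1C2 | intermediate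
9 | tricyclic ketol (10β-hydroxy-9,11-cycloeremophilan-2-one) | CC1(C)[C@H]2C[C@@]3(C)[C@](O)(CC(=O)C[C@@H]3C)[C@@H]1C2 | intermediate
10 | tricyclic enone, 9,11-cycloeremophil-1(10)-en-2-one (cyclobutane C7–C8–C9–C11 on the β-face) | CC1(C)[C@H]2C[C@@]3(C)C(=CC(=O)C[C@@H]3C)[C@@H]1C2 | intermediate
11 | eremophila-1,9-diene-2,11-diyl diacetate | CC(C)(OC(C)=O)[C@H]1C[C@@]2(C)C(C=C(OC(C)=O)C[C@@H]2C)=CC1 | intermediate
12 | 11-acetoxy-9-bromoeremophil-1(10)-en-2-one (C9 epimers) | CC(C)(OC(C)=O)[C@H]1C[C@@]2(C)C(=CC(=O)C[C@@H]2C)C(Br)C1 | intermediate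
13 | 11-acetoxyeremophila-1(10),8-dien-2-one | CC(C)(OC(C)=O)[C@H]1C[C@@]2(C)C(=CC(=O)C[C@@H]2C)C=C1 | intermediate
14 | 11-acetoxy-8α,9α-dihydroxyeremophil-1(10)-en-2-one | CC(C)(OC(C)=O)[C@H]1C[C@@]2(C)C(=CC(=O)C[C@@H]2C)[C@H](O)[C@@H]1O | intermediate
15 | 11-acetoxy-8α,9α-(isopropylidenedioxy)eremophil-1(10)-en-2-one | CC(C)(OC(C)=O)[C@H]1C[C@@]2(C)C(=CC(=O)C[C@@H]2C)[C@H](OC(C)(C)O3)[C@@H]13 | intermediate
16 | 8α,9α-(isopropylidenedioxy)eremophil-1(10)-ene-2β,11-diol | CC(C)(O)[C@H]1C[C@@]2(C)C(=C[C@H](O)C[C@@H]2C)[C@H](OC(C)(C)O3)[C@@H]13 | intermediate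
17 | 8α,9α-(isopropylidenedioxy)-10βH-eremophilane-2β,11-diol (cis-fused) | CC(C)(O)[C@H]1C[C@@]2(C)[C@H](C[C@H](O)C[C@@H]2C)[C@H](OC(C)(C)O3)[C@@H]13 | intermediate
18 | 11-hydroxy-8α,9α-(isopropylidenedioxy)-10βH-eremophilan-2-one | CC(C)(O)[C@H]1C[C@@]2(C)[C@H](CC(=O)C[C@@H]2C)[C@H](OC(C)(C)O3)[C@@H]13 | intermediate
19 | 8α,9α-(isopropylidenedioxy)-10βH-eremophil-11-en-2-one | C=C(C)[C@H]1C[C@@]2(C)[C@H](CC(=O)C[C@@H]2C)[C@H](OC(C)(C)O3)[C@@H]13 | intermediate
20 | 8α,9α-dihydroxy-10βH-eremophil-11-en-2-one | C=C(C)[C@H]1C[C@@]2(C)[C@H](CC(=O)C[C@@H]2C)[C@H](O)[C@@H]1O | intermediate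
21 | 8α-acetoxy-9α-hydroxy-10βH-eremophil-11-en-2-one | C=C(C)[C@H]1C[C@@]2(C)[C@H](CC(=O)C[C@@H]2C)[C@H](O)[C@@H]1OC(C)=O | intermediate
22 | (4S,5R,7R,8R,9S,10S)-8-acetoxy-9-[(E)-2-methylbut-2-enoyloxy]eremophil-11-en-2-one (CNP0204573.1) | C=C(C)[C@H]1C[C@@]2(C)[C@H](CC(=O)C[C@@H]2C)[C@H](OC(=O)/C(C)=C/C)[C@@H]1OC(C)=O | target

**Totals**
Total step count: 15. Longest linear sequence: 15 steps, from (−)-β-pinene 1 to 22; the route is linear and 6 is purchased.

**Steps most likely to fail, with fallbacks**

Step 3 (Michael addition). It builds a quaternary centre next to a tertiary one, the adduct can revert, and the C4 ratio rests on the chelated transition state. The fallback sets out from 5: silylation (LDA, TMSCl, THF, −78 °C) gives 3-methylnopinone trimethylsilyl enol ether F1, which is added to 6 with TiCl4 in CH2Cl2 at −78 °C (Mukaiyama–Michael, irreversible, Lewis-acid manifold instead of the metal enolate). Aqueous work-up brings the route back at diketone 8; any C4 epimer is separated at the crystalline enone 10.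

Step 5 (cyclobutane fragmentation with acetate capture). The tertiary cation may lose a proton instead of being trapped, and the enone may give only a cross-conjugated dienol acetate. The fallback sets out from 10: dry HCl in AcOH at 20 °C effects the protic fragmentation with chloride capture to give 11-chloroeremophil-1(10)-en-2-one F2. Silver acetate in AcOH exchanges the tertiary chloride to give 11-acetoxyeremophil-1(10)-en-2-one F3. Dehydrogenation of F3 with chloranil in refluxing t-BuOH (quinone dehydrogenation instead of the dienol acetate/NBS sequence) brings the route back at dienone 13.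

Step 12 (dehydration to the isopropenyl group). The Δ7(11) isomer may form in a larger share than expected. The fallback sets out from 18: acetylation of the tertiary alcohol (Ac2O, DMAP, Et3N, 40 °C) gives 11-acetoxy-8α,9α-(isopropylidenedioxy)-10βH-eremophilan-2-one F4. Flash vacuum pyrolysis of F4 (450 °C, 0.05 Torr) is a reagent-free thermal syn-elimination of acetic acid with no cationic character and a statistical preference for the methyl hydrogens. It brings the route back at 19.

**Further compounds**
F1 | step 3 | 3-methylnopinone trimethylsilyl enol ether | CC1(C)[C@H]2CC(C)=C(O[Si](C)(C)C)[C@@H]1C2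
F2 | step 5 | 11-chloroeremophil-1(10)-en-2-one (4β,5β-dimethyl, 7β side chain) | CC(C)(Cl)[C@H]1C[C@@]2(C)C(=CC(=O)C[C@@H]2C)CC1
F3 | step 5 | 11-acetoxyeremophil-1(10)-en-2-one (4β,5β-dimethyl, 7β side chain) | CC(C)(OC(C)=O)[C@H]1C[C@@]2(C)C(=CC(=O)C[C@@H]2C)CC1
F4 | step 12 | 11-acetoxy-8α,9α-(isopropylidenedioxy)-10βH-eremophilan-2-one | CC(C)(OC(C)=O)[C@H]1C[C@@]2(C)[C@H](CC(=O)C[C@@H]2C)[C@H](OC(C)(C)O3)[C@@H]13
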